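(The readings were computed on assumed constants; scatter was added.)

Count lifetimes. Winter, dusk and autumn differ in temperature and share one charge, in which Q stands below G as the limiting reagent. I shall count how many lifetimes of Q each of them has lived when it is read.

| flask | G | Q | E | D | temperature | remark | time |
|---|---|---|---|---|---|---|---|
| Saturday's | 0.25 M | 1.1 equiv | 5 equiv | 9.9 mol% | 0 °C | run made earlier |  |
| Friday's | 0.25 M | 1.8 equiv | 5 equiv | 9.9 mol% | 20 °C | run made earlier |  |
| winter | 0.25 M | 0.800 equiv | 5.00 equiv | 9.9 mol% | 35 °C |  | 8.0 h |
| dusk | 0.25 M | 0.800 equiv | 5.00 equiv | 9.9 mol% | 5 °C |  | 8.0 h |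
| autumn | 0.25 M | 0.800 equiv | 5.00 equiv | 9.9 mol% | 20 °C |  | 8.0 h |

| run | time / h | L / % | G / % |
|---|---|---|---|
| Saturday's | 4.00 | 17.4 | 84.3 |
| Saturday's | 8.00 | 26.4 | 73.0 |
| Saturday's | 15.0 | 35.9 | 61.0 |
| Saturday's | 30.0 | 51.1 | 49.8 |
| Friday's | 0.833 | 33.5 | 68.6 |
| Friday's | 2.00 | 55.9 | 46.1 |
| Friday's | 4.00 | 70.4 | 29.3 |
| Friday's | 10.0 | 84.5 | 16.3 |

(each reading ± 1 percentage point)

- the flask that comes out highest in amount of L, in percent of the G charged, or "all alike" when all lie within 1.5 percentage points (winter / dusk / autumn / all alike)
- L at the end, in percent of the G charged, winter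
- L at the end, in percent of the G charged, dusk
- L at the end, in percent of the G charged, autumn

- steps that have been proposed: G + Q + D -> D + L; E + Q + D -> D + Z; 2 E -> J

The first readings give the rate. In Friday's run G fell to 68.6 % of its charge by 0.833 h. The log of that fraction, over the time and over the 1.8 equiv of Q, gives 0.251 h⁻¹ per equivalent of Q. Saturday's first reading gives 0.0388 h⁻¹ in the same way, at 0 °C against 20 °C, so a factor of 6.48, as a reading. Each Q taken by G costs one G, so while G stands near its full charge, the fraction of Q left falls through G with this same constant, whatever the charge of Q, at this charge of G and D. The inverse is a pseudo-first-order lifetime of Q against G. Any loss of Q to E shortens it and the fall of G lengthens it, so I take these figures as a scale and not as exact times.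

Spreading that factor evenly over the degrees gives my ladder. Winter has 0.980 h, shorter than autumn's 3.98 h. Autumn's is shorter than the reading time of 8.0 h, and dusk's 16.2 h is longer than that time. Winter thus lives 8.16 lifetimes and autumn 2.01, while the dusk count, the reading time over the lifetime of Q at dusk, is 0.495. So by this count winter should be furthest along with its Q, autumn next, and dusk still at work. That gives me an order, winter, autumn, dusk, but no yields.

The forecast, with slopes a little above mine (0.27 at Friday's temperature), names winter. It gives 51 % (46 % to 57 %) for winter, 27 % (23 % to 31 %) for dusk, and 47 % (43 % to 51 %) for autumn, which it calls “still slightly short of the limit”.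

The flasks give 53.1 % in winter, 46.1 % in autumn and 27.5 % in dusk, so winter leads, and each value stands inside the forecast's range.

    G + Q + D → D + L (k = 49.0 L² mol⁻² h⁻¹, Ea = 62.0 kJ mol⁻¹)
    E + Q + D → D + Z (k = 6.30 L² mol⁻² h⁻¹, Ea = 60.0 kJ mol⁻¹)
    2 E → J (k = 0.0860 L mol⁻¹ h⁻¹, Ea = 75.0 kJ mol⁻¹)
    (constants at 20 °C)

At 0.495 lifetimes, dusk still holds 42.1 % of its Q and 72.5 % of its G. Two things act together on its L: the early hour, since dusk read at 80.0 h stands at 48.6 %, and the wearing away of Q, since with Q held dusk reaches 38.9 %. The hour weighs more. Autumn, on the same charges, lives 0.495 lifetimes in 1.97 h, so its neighbour read at 2.0 h should match dusk, and it gives 27.6 % of L.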